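**Retrosynthetic overview**

1. Numbering used throughout is that of the target, a bicyclo[3.2.1]oct-2-en-8-one: C1 (allyl bridgehead), C2=C3(OMe), C4(OAc), C5(OMe bridgehead), C6 (aryl), C7 (methyl), C8 (bridging C=O). The C8 ketone, C4 acetate and C3 methoxy group are all derived late from the bicyclic enone 24 (C2=C3–C4=O, C8–OH).
2. The C5–C8 bond closes the five-membered ring C1–C8–C5–C6–C7 and the six-membered ring C1–C2–C3–C4–C5–C8 at once; it is cut as a transannular Mukaiyama aldol inside a cycloheptadiene. The C1 quaternary centre is cut as a deconjugative allylation.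
3. The plan rests on one feature: the trans C6-aryl/C7-methyl pair lies in the seven-membered ring C1–C7 on the side opposite C3, exactly where a cis-divinylcyclopropane built on C2–C3–C4 makes its new bond. Ring C1–C7 and the C6–C7 bond are therefore cut together as a Cope rearrangement of a 1-siloxy-1,2-divinylcyclopropane.
4. The cyclopropane (C2, C3, C4) comes from a Kulinkovich reaction of a Z α-methoxycinnamate (syringaldehyde + methyl methoxyacetate) with a 4-silyloxybutyl Grignard reagent; the chain is oxidised to the ester and condensed with acetaldehyde to give the second alkenyl arm.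
5. Order of ring formation: cyclopropane (step 4), seven-membered ring (step 9), bridged five/six-membered pair (step 13).

Key step: step 9

Abbreviations: Ar = 4-(tert-butyldimethylsilyloxy)-3,5-dimethoxyphenyl; TBS = tert-butyldimethylsilyl; TES = triethylsilyl; TADDOL = trans-2,2-dimethyl-α,α,α′,α′-tetraphenyl-1,3-dioxolane-4,5-dimethanol.
The TADDOL titanate is used as the enantiomer that delivers the (1R,2R)-cyclopropanol 10.
Remark: the C8 carbinol configuration (24–31) and the epoxide face (26, 27) are not controlled and are erased later, so their SMILES leave these centres open.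

**Route**

Step 1
Reactants: 1 syringaldehyde
Product: 2 4-(tert-butyldimethylsilyloxy)-3,5-dimethoxybenzaldehyde
Conditions: TBSCl, imidazole, DMF, 20 °C
Reagents that add atoms: tert-butyldimethylsilyl chloride, CC(C)(C)[Si](C)(C)Cl
Why: Imidazole-promoted silyl ether formation masks the acidic phenol for the enolate, Grignard and titanium steps.

Step 2
Reactants: 2 4-(tert-butyldimethylsilyloxy)-3,5-dimethoxybenzaldehyde; 3 methyl methoxyacetate
Product: 6 methyl (Z)-3-Ar-2-methoxyprop-2-enoate, via aldol adduct 4 (not isolated), via aldol mesylate 5 (not isolated)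
Conditions: LiN(iPr)2, THF, −78 °C; MsCl, −78 → 0 °C; DBU, 0 → 20 °C
Reagents that add atoms: none
Why: Lithium-enolate aldol addition followed by E1cB elimination of the mesylate should give the more stable Z enoate (aryl trans to the ester carbon), which places the aryl group trans to the future cyclopropane.

Step 3
Reactants: 7 4-bromobutan-1-ol
Product: 8 (4-bromobutoxy)triethylsilane
Conditions: Et3SiCl, imidazole, CH2Cl2, 0 °C
Reagents that add atoms: chlorotriethylsilane, CC[Si](Cl)(CC)CC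
Why: Silyl ether formation; TES is chosen because a primary TES ether survives Grignard formation and is later oxidised directly under Swern conditions without an acidic deprotection that would endanger the enol ether.

Step 4
Reactants: 6 methyl (Z)-3-Ar-2-methoxyprop-2-enoate; 8 (4-bromobutoxy)triethylsilane
Product: 10 (1R,2R)-1-[(Z)-2-Ar-1-methoxyethenyl]-2-[2-(triethylsilyloxy)ethyl]cyclopropan-1-ol, via Grignard reagent 9 (not isolated)
Conditions: Mg, THF, 40 °C (8 → 9); then slow addition of 9 (2.5 equiv) to 6, Ti(OiPr)4 (1 equiv), TADDOL (1 equiv; ligand enantiomer chosen for (1R,2R)-10), THF, 0 → 20 °C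
Reagents that add atoms: none
Why: Kulinkovich hydroxycyclopropanation, in which the titanacyclopropane formed from two equivalents of 9 acts as a 1,2-dicarbanion on the ester; its inherent cis-dialkyl selectivity places the alkenyl arm and the silyloxyethyl chain on the same ring face, and the C2-symmetric titanium TADDOLate selects the enantiotopic face.

Step 5
Reactants: 10 (1R,2R)-1-[(Z)-2-Ar-1-methoxyethenyl]-2-[2-(triethylsilyloxy)ethyl]cyclopropan-1-ol
Product: 11 (1R,2R)-1-(tert-butyldimethylsilyloxy)-1-[(Z)-2-Ar-1-methoxyethenyl]-2-[2-(triethylsilyloxy)ethyl]cyclopropane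
Conditions: TBSOTf, 2,6-lutidine, CH2Cl2, −78 → 0 °C
Reagents that add atoms: tert-butyldimethylsilyl triflate, CC(C)(C)[Si](C)(C)OS(=O)(=O)C(F)(F)F
Why: Silyl triflate silylation of the tertiary cyclopropanol under buffered conditions blocks homoenolate ring opening and installs the siloxy group that becomes the C4 enol ether.

Step 6
Reactants: 11 (1R,2R)-1-(tert-butyldimethylsilyloxy)-1-[(Z)-2-Ar-1-methoxyethenyl]-2-[2-(triethylsilyloxy)ethyl]cyclopropane
Product: 12 2-[(1S,2R)-2-(tert-butyldimethylsilyloxy)-2-[(Z)-2-Ar-1-methoxyethenyl]cyclopropyl]acetaldehyde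
Conditions: (COCl)2, DMSO, CH2Cl2, −78 → −30 °C; Et3N
Reagents that add atoms: none
Why: Under Swern conditions a primary triethylsilyl ether is attacked by the chlorosulfonium salt and oxidised straight to the aldehyde, while the tertiary and aryl TBS ethers and the acid-sensitive enol ether stay untouched.

Step 7
Reactants: 12 2-[(1S,2R)-2-(tert-butyldimethylsilyloxy)-2-[(Z)-2-Ar-1-methoxyethenyl]cyclopropyl]acetaldehyde
Product: 14 methyl 2-[(1S,2R)-2-(tert-butyldimethylsilyloxy)-2-[(Z)-2-Ar-1-methoxyethenyl]cyclopropyl]acetate, via carboxylic acid 13 (not isolated)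
Conditions: NaClO2, NaH2PO4, 2-methyl-2-butene, t-BuOH/H2O, 0 °C; then Me3SiCHN2, MeOH/toluene, 0 °C
Reagents that add atoms: sodium chlorite, [Na+].[O-]Cl=O; trimethylsilyldiazomethane, C[Si](C)(C)C=[N+]=[N-]
Why: Pinnick oxidation with an excess of hypochlorite scavenger followed by diazoalkane esterification gives the ester without acid or base strong enough to harm the enol ether or the silyl ethers.

Step 8
Reactants: 14 methyl 2-[(1S,2R)-2-(tert-butyldimethylsilyloxy)-2-[(Z)-2-Ar-1-methoxyethenyl]cyclopropyl]acetate; 15 acetaldehyde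
Product: 18 methyl (E)-2-[(1S,2R)-2-(tert-butyldimethylsilyloxy)-2-[(Z)-2-Ar-1-methoxyethenyl]cyclopropyl]but-2-enoate, via aldol adduct 16 (not isolated), via aldol mesylate 17 (not isolated)
Conditions: LiN(iPr)2, THF, −78 °C; 15; MsCl, −78 → 0 °C; DBU, 0 → 20 °C
Reagents that add atoms: none
Why: Ester-enolate aldol addition and E1cB dehydration should favour the E (tiglate-type) ethylidene ester with methyl trans to the ester and therefore cis to the cyclopropane; any Z isomer is removed by chromatography or by its much faster rearrangement on gentle warming.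

Step 9
Reactants: 18 methyl (E)-2-[(1S,2R)-2-(tert-butyldimethylsilyloxy)-2-[(Z)-2-Ar-1-methoxyethenyl]cyclopropyl]but-2-enoate
Product: 19 methyl (6R,7S)-6-Ar-4-(tert-butyldimethylsilyloxy)-5-methoxy-7-methylcyclohepta-1,4-diene-1-carboxylate
Conditions: o-xylene (degassed), BHT (cat.), 140 °C, base-washed sealed tube
Reagents that add atoms: none
Why: A concerted thermal [3,3] shift (divinylcyclopropane–cycloheptadiene Cope rearrangement) passes through the only attainable geometry, the boat with both alkenyl arms folded over the three-membered ring, and is driven by release of ring strain; the closest known reaction type is the rearrangement of other siloxy-substituted cis-divinylcyclopropanes. The seven-membered ring C1–C7 closes by ring enlargement: the C6–C7 bond forms between the two alkene termini as the cyclopropane bond C2–C4 breaks, leaving C1=C2 and C4=C5 as cis ring alkenes. C7 is controlled by the E enoate, whose methyl group is cis to the ring (inside), and C6 by the Z enol ether, whose aryl group is trans to the ring (outside); one inside and one outside terminus end up trans, and the (1S,2R) cyclopropane decides that the (6R,7S) enantiomer forms. The step needs the two arms cis on the ring, which the Kulinkovich reaction secures, and geometrically pure alkenes, which steps 2 and 8 secure. The inside methyl group raises the barrier, hence 140 °C, and the product emerges with a regiodefined C4 silyl enol ether and the C1 enoate whose carbonyl carbon becomes C8.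

Step 10
Reactants: 19 methyl (6R,7S)-6-Ar-4-(tert-butyldimethylsilyloxy)-5-methoxy-7-methylcyclohepta-1,4-diene-1-carboxylate; 20 allyl bromide
Product: 21 methyl (1R,6R,7S)-1-allyl-6-Ar-4-(tert-butyldimethylsilyloxy)-5-methoxy-7-methylcyclohepta-2,4-diene-1-carboxylate
Conditions: LiN(iPr)2, THF/HMPA, −78 °C; 20, −78 → −40 °C
Reagents that add atoms: none
Why: Deconjugative α-alkylation of the extended ester enolate formed by deprotonation at the doubly allylic C3 moves the alkene to C2=C3; allylic 1,3-strain with the enolate oxygens should hold the C7 methyl pseudoaxial so that it covers one face of C1, and the allyl group should enter trans to it, leaving the ester carbon (future C8) cis to methyl as the bridge requires.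

Step 11
Reactants: 21 methyl (1R,6R,7S)-1-allyl-6-Ar-4-(tert-butyldimethylsilyloxy)-5-methoxy-7-methylcyclohepta-2,4-diene-1-carboxylate
Product: 22 [(1R,6R,7S)-1-allyl-6-Ar-4-(tert-butyldimethylsilyloxy)-5-methoxy-7-methylcyclohepta-2,4-dien-1-yl]methanol
Conditions: iBu2AlH (3 equiv), CH2Cl2, −78 → 0 °C; aq. KNa tartrate
Reagents that add atoms: none
Why: Aluminium hydride reduction of the hindered ester to the primary alcohol leaves the silyl enol ether and the aryl silyl ether intact.

Step 12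
Reactants: 22 [(1R,6R,7S)-1-allyl-6-Ar-4-(tert-butyldimethylsilyloxy)-5-methoxy-7-methylcyclohepta-2,4-dien-1-yl]methanol
Product: 23 (1R,6R,7S)-1-allyl-6-Ar-4-(tert-butyldimethylsilyloxy)-5-methoxy-7-methylcyclohepta-2,4-diene-1-carbaldehyde
Conditions: Dess–Martin periodinane, NaHCO3, CH2Cl2, 0 °C
Reagents that add atoms: none
Why: Buffered Dess–Martin oxidation gives the non-enolisable neopentyl aldehyde without touching the silyl dienol ether.

Step 13
Reactants: 23 (1R,6R,7S)-1-allyl-6-Ar-4-(tert-butyldimethylsilyloxy)-5-methoxy-7-methylcyclohepta-2,4-diene-1-carbaldehyde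
Product: 24 1-allyl-6-endo-Ar-8-hydroxy-5-methoxy-7-exo-methylbicyclo[3.2.1]oct-2-en-4-one
Conditions: BF3·OEt2 (1.1 equiv), CH2Cl2, −78 °C; aq. NaHCO3
Reagents that add atoms: none
Why: Transannular Mukaiyama aldol in which the BF3-activated C8 aldehyde on C1 is attacked by C5 of the C4-siloxy/C5-methoxy enol ether, the only face of C5 that C8 can reach, so C5 is set by C1; loss of the silyl group leaves the C4 ketone conjugated with C2=C3.

Step 14
Reactants: 24 1-allyl-6-endo-Ar-8-hydroxy-5-methoxy-7-exo-methylbicyclo[3.2.1]oct-2-en-4-one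
Product: 25 1-allyl-6-endo-Ar-5-methoxy-7-exo-methyl-8-(triethylsilyloxy)bicyclo[3.2.1]oct-2-en-4-one
Conditions: Et3SiOTf, 2,6-lutidine, CH2Cl2, −78 → 0 °C
Reagents that add atoms: triethylsilyl triflate, CC[Si](CC)(CC)OS(=O)(=O)C(F)(F)F
Why: Silylation of the β-hydroxy ketone blocks retro-aldol opening of the new bridge in the two basic steps that follow and keeps C8 at the alcohol level, because a C4,C8-dione would risk retro-Claisen cleavage and unselective reduction.

Step 15
Reactants: 25 1-allyl-6-endo-Ar-5-methoxy-7-exo-methyl-8-(triethylsilyloxy)bicyclo[3.2.1]oct-2-en-4-one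
Product: 26 1-allyl-2,3-epoxy-6-endo-(4-hydroxy-3,5-dimethoxyphenyl)-5-methoxy-7-exo-methyl-8-(triethylsilyloxy)bicyclo[3.2.1]octan-4-one
Conditions: 30% H2O2, NaOH, MeOH, 0 → 20 °C
Reagents that add atoms: hydrogen peroxide, OO
Why: Weitz–Scheffer nucleophilic epoxidation attacks only the electron-poor C2=C3 enone and spares the allyl group; the alkaline methanol also removes the aryl silyl ether, which is intended because the phenol is masked again as its acetate in step 18.

Step 16
Reactants: 26 1-allyl-2,3-epoxy-6-endo-(4-hydroxy-3,5-dimethoxyphenyl)-5-methoxy-7-exo-methyl-8-(triethylsilyloxy)bicyclo[3.2.1]octan-4-one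
Product: 28 1-allyl-6-endo-(4-hydroxy-3,5-dimethoxyphenyl)-3,5-dimethoxy-7-exo-methyl-8-(triethylsilyloxy)bicyclo[3.2.1]oct-2-en-4-one, via hydroxy methoxy ketone 27 (not isolated)
Conditions: NaOMe, MeOH, 60 °C; aq. NH4Cl
Reagents that add atoms: methanol (as sodium methoxide), CO
Why: Methoxide opens the epoxy ketone by SN2 attack at C3, the carbon α to the carbonyl, and E1cB loss of the C2 hydroxyl restores C2=C3, the established conversion of α,β-epoxy ketones into α-methoxy enones.

Step 17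
Reactants: 28 1-allyl-6-endo-(4-hydroxy-3,5-dimethoxyphenyl)-3,5-dimethoxy-7-exo-methyl-8-(triethylsilyloxy)bicyclo[3.2.1]oct-2-en-4-one
Product: 29 1-allyl-6-endo-(4-hydroxy-3,5-dimethoxyphenyl)-3,5-dimethoxy-7-exo-methyl-8-(triethylsilyloxy)bicyclo[3.2.1]oct-2-en-4-endo-ol
Conditions: NaBH4, CeCl3·7H2O, MeOH, −78 → −20 °C
Reagents that add atoms: none
Why: Luche 1,2-reduction, in which hydride should reach C4 from the open exo face because the endo C6-aryl group lies directly under the ketone, so the hydroxyl ends on the face turned toward the C6–C7 bridge, cis to the aryl group, which is the (4R) configuration of the target.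

Step 18
Reactants: 29 1-allyl-6-endo-(4-hydroxy-3,5-dimethoxyphenyl)-3,5-dimethoxy-7-exo-methyl-8-(triethylsilyloxy)bicyclo[3.2.1]oct-2-en-4-endo-ol
Product: 30 1-allyl-6-endo-(4-acetoxy-3,5-dimethoxyphenyl)-3,5-dimethoxy-7-exo-methyl-8-(triethylsilyloxy)bicyclo[3.2.1]oct-2-en-4-endo-yl acetate
Conditions: Ac2O, pyridine, DMAP (cat.), CH2Cl2, 20 °C
Reagents that add atoms: acetic anhydride, CC(=O)OC(C)=O
Why: DMAP-catalysed acylation installs the C4 acetate of the target and at the same time masks the phenol against the oxidant of step 20.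

Step 19
Reactants: 30 1-allyl-6-endo-(4-acetoxy-3,5-dimethoxyphenyl)-3,5-dimethoxy-7-exo-methyl-8-(triethylsilyloxy)bicyclo[3.2.1]oct-2-en-4-endo-yl acetate
Product: 31 1-allyl-6-endo-(4-acetoxy-3,5-dimethoxyphenyl)-8-hydroxy-3,5-dimethoxy-7-exo-methylbicyclo[3.2.1]oct-2-en-4-endo-yl acetate
Conditions: HF·pyridine, pyridine, THF, 0 → 20 °C
Reagents that add atoms: none
Why: Buffered fluoride cleavage of the TES ether spares both acetates and the enol ether; the C4 acetate lies anti to the C5–C8 bond and so cannot migrate to the C8 hydroxyl.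

Step 20
Reactants: 31 1-allyl-6-endo-(4-acetoxy-3,5-dimethoxyphenyl)-8-hydroxy-3,5-dimethoxy-7-exo-methylbicyclo[3.2.1]oct-2-en-4-endo-yl acetate
Product: 32 1-allyl-6-endo-(4-acetoxy-3,5-dimethoxyphenyl)-3,5-dimethoxy-7-exo-methyl-8-oxobicyclo[3.2.1]oct-2-en-4-endo-yl acetate
Conditions: Dess–Martin periodinane, NaHCO3, CH2Cl2, 20 °C
Reagents that add atoms: none
Why: Dess–Martin oxidation of the hindered bridging carbinol gives the C8 ketone and removes the uncontrolled C8 stereocentre; the product has no α-hydrogen, so the β-acetoxy group cannot eliminate.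

Step 21
Reactants: 32 1-allyl-6-endo-(4-acetoxy-3,5-dimethoxyphenyl)-3,5-dimethoxy-7-exo-methyl-8-oxobicyclo[3.2.1]oct-2-en-4-endo-yl acetate
Product: 33 (1S,4R,5S,6R,7S)-1-allyl-6-(4-hydroxy-3,5-dimethoxyphenyl)-3,5-dimethoxy-7-methyl-8-oxobicyclo[3.2.1]oct-2-en-4-yl acetate
Conditions: NH4OAc, MeOH/H2O (4:1), 20 °C
Reagents that add atoms: none
Why: Chemoselective solvolysis of the aryl acetate, whose phenoxide is by far the better leaving group, should leave the hindered secondary alkyl acetate in place.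

**Compound list**

1 | syringaldehyde | COc1cc(C=O)cc(OC)c1O | starting material
2 | 4-(tert-butyldimethylsilyloxy)-3,5-dimethoxybenzaldehyde | COc1cc(C=O)cc(OC)c1O[Si](C)(C)C(C)(C)C | intermediate
3 | methyl methoxyacetate | COCC(=O)OC | starting material
4 | methyl 3-Ar-3-hydroxy-2-methoxypropanoate (diastereomer mixture) | COC(=O)C(OC)C(O)c1cc(OC)c(O[Si](C)(C)C(C)(C)C)c(OC)c1 | intermediate
5 | methyl 3-Ar-2-methoxy-3-(methylsulfonyloxy)propanoate | COC(=O)C(OC)C(OS(C)(=O)=O)c1cc(OC)c(O[Si](C)(C)C(C)(C)C)c(OC)c1 | intermediate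
6 | methyl (Z)-3-Ar-2-methoxyprop-2-enoate | COC(=O)/C(OC)=C/c1cc(OC)c(O[Si](C)(C)C(C)(C)C)c(OC)c1 | intermediate
7 | 4-bromobutan-1-ol | OCCCCBr | starting material
8 | (4-bromobutoxy)triethylsilane | CC[Si](CC)(CC)OCCCCBr | intermediate
9 | [4-(triethylsilyloxy)butyl]magnesium bromide | CC[Si](CC)(CC)OCCCC[Mg]Br | intermediate
10 | (1R,2R)-1-[(Z)-2-Ar-1-methoxyethenyl]-2-[2-(triethylsilyloxy)ethyl]cyclopropan-1-ol (alkenyl arm and side chain cis) | CC[Si](CC)(CC)OCC[C@@H]1C[C@]1(O)/C(OC)=C/c1cc(OC)c(O[Si](C)(C)C(C)(C)C)c(OC)c1 | intermediate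
11 | (1R,2R)-1-(tert-butyldimethylsilyloxy)-1-[(Z)-2-Ar-1-methoxyethenyl]-2-[2-(triethylsilyloxy)ethyl]cyclopropane | CC[Si](CC)(CC)OCC[C@@H]1C[C@]1(O[Si](C)(C)C(C)(C)C)/C(OC)=C/c1cc(OC)c(O[Si](C)(C)C(C)(C)C)c(OC)c1 | intermediate
12 | 2-[(1S,2R)-2-(tert-butyldimethylsilyloxy)-2-[(Z)-2-Ar-1-methoxyethenyl]cyclopropyl]acetaldehyde | O=CC[C@@H]1C[C@]1(O[Si](C)(C)C(C)(C)C)/C(OC)=C/c1cc(OC)c(O[Si](C)(C)C(C)(C)C)c(OC)c1 | intermediate
13 | 2-[(1S,2R)-2-(tert-butyldimethylsilyloxy)-2-[(Z)-2-Ar-1-methoxyethenyl]cyclopropyl]acetic acid | OC(=O)C[C@@H]1C[C@]1(O[Si](C)(C)C(C)(C)C)/C(OC)=C/c1cc(OC)c(O[Si](C)(C)C(C)(C)C)c(OC)c1 | intermediate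
14 | methyl 2-[(1S,2R)-2-(tert-butyldimethylsilyloxy)-2-[(Z)-2-Ar-1-methoxyethenyl]cyclopropyl]acetate | COC(=O)C[C@@H]1C[C@]1(O[Si](C)(C)C(C)(C)C)/C(OC)=C/c1cc(OC)c(O[Si](C)(C)C(C)(C)C)c(OC)c1 | intermediate
15 | acetaldehyde | CC=O | starting material
16 | methyl 2-[(1S,2R)-2-(tert-butyldimethylsilyloxy)-2-[(Z)-2-Ar-1-methoxyethenyl]cyclopropyl]-3-hydroxybutanoate (diastereomer mixture at C2 and C3 of the chain) | COC(=O)C(C(C)O)[C@@H]1C[C@]1(O[Si](C)(C)C(C)(C)C)/C(OC)=C/c1cc(OC)c(O[Si](C)(C)C(C)(C)C)c(OC)c1 | intermediate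
17 | 3-O-mesylate of 16 | COC(=O)C(C(C)OS(C)(=O)=O)[C@@H]1C[C@]1(O[Si](C)(C)C(C)(C)C)/C(OC)=C/c1cc(OC)c(O[Si](C)(C)C(C)(C)C)c(OC)c1 | intermediate
18 | methyl (E)-2-[(1S,2R)-2-(tert-butyldimethylsilyloxy)-2-[(Z)-2-Ar-1-methoxyethenyl]cyclopropyl]but-2-enoate (the two alkenyl arms cis) | COC(=O)/C(=C/C)[C@@H]1C[C@]1(O[Si](C)(C)C(C)(C)C)/C(OC)=C/c1cc(OC)c(O[Si](C)(C)C(C)(C)C)c(OC)c1 | intermediate
19 | methyl (6R,7S)-6-Ar-4-(tert-butyldimethylsilyloxy)-5-methoxy-7-methylcyclohepta-1,4-diene-1-carboxylate (aryl and methyl trans) | COC(=O)C1=CCC(O[Si](C)(C)C(C)(C)C)=C(OC)[C@@H](c2cc(OC)c(O[Si](C)(C)C(C)(C)C)c(OC)c2)[C@@H]1C | intermediate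
20 | allyl bromide | C=CCBr | starting material
21 | methyl (1R,6R,7S)-1-allyl-6-Ar-4-(tert-butyldimethylsilyloxy)-5-methoxy-7-methylcyclohepta-2,4-diene-1-carboxylate (allyl trans to methyl) | C=CC[C@@]1(C(=O)OC)C=CC(O[Si](C)(C)C(C)(C)C)=C(OC)[C@@H](c2cc(OC)c(O[Si](C)(C)C(C)(C)C)c(OC)c2)[C@@H]1C | intermediate
22 | [(1R,6R,7S)-1-allyl-6-Ar-4-(tert-butyldimethylsilyloxy)-5-methoxy-7-methylcyclohepta-2,4-dien-1-yl]methanol | C=CC[C@@]1(CO)C=CC(O[Si](C)(C)C(C)(C)C)=C(OC)[C@@H](c2cc(OC)c(O[Si](C)(C)C(C)(C)C)c(OC)c2)[C@@H]1C | intermediate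
23 | (1R,6R,7S)-1-allyl-6-Ar-4-(tert-butyldimethylsilyloxy)-5-methoxy-7-methylcyclohepta-2,4-diene-1-carbaldehyde | C=CC[C@@]1(C=O)C=CC(O[Si](C)(C)C(C)(C)C)=C(OC)[C@@H](c2cc(OC)c(O[Si](C)(C)C(C)(C)C)c(OC)c2)[C@@H]1C | intermediate
24 | 1-allyl-6-endo-Ar-8-hydroxy-5-methoxy-7-exo-methylbicyclo[3.2.1]oct-2-en-4-one (aryl on the side of the C2–C4 bridge, methyl on the side of C8; C8 open) | C=CC[C@]12C=CC(=O)[C@](OC)(C1O)[C@@H](c1cc(OC)c(O[Si](C)(C)C(C)(C)C)c(OC)c1)[C@@H]2C | intermediate
25 | 8-O-triethylsilyl ether of 24 | C=CC[C@]12C=CC(=O)[C@](OC)(C1O[Si](CC)(CC)CC)[C@@H](c1cc(OC)c(O[Si](C)(C)C(C)(C)C)c(OC)c1)[C@@H]2C | intermediate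
26 | 1-allyl-2,3-epoxy-6-endo-(4-hydroxy-3,5-dimethoxyphenyl)-5-methoxy-7-exo-methyl-8-(triethylsilyloxy)bicyclo[3.2.1]octan-4-one (epoxide face open) | C=CC[C@]12C3OC3C(=O)[C@](OC)(C1O[Si](CC)(CC)CC)[C@@H](c1cc(OC)c(O)c(OC)c1)[C@@H]2C | intermediate
27 | 1-allyl-2-hydroxy-6-endo-(4-hydroxy-3,5-dimethoxyphenyl)-3,5-dimethoxy-7-exo-methyl-8-(triethylsilyloxy)bicyclo[3.2.1]octan-4-one | C=CC[C@]12C(O)C(OC)C(=O)[C@](OC)(C1O[Si](CC)(CC)CC)[C@@H](c1cc(OC)c(O)c(OC)c1)[C@@H]2C | intermediate
28 | 1-allyl-6-endo-(4-hydroxy-3,5-dimethoxyphenyl)-3,5-dimethoxy-7-exo-methyl-8-(triethylsilyloxy)bicyclo[3.2.1]oct-2-en-4-one | C=CC[C@]12C=C(OC)C(=O)[C@](OC)(C1O[Si](CC)(CC)CC)[C@@H](c1cc(OC)c(O)c(OC)c1)[C@@H]2C | intermediate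
29 | 1-allyl-6-endo-(4-hydroxy-3,5-dimethoxyphenyl)-3,5-dimethoxy-7-exo-methyl-8-(triethylsilyloxy)bicyclo[3.2.1]oct-2-en-4-ol, 4-OH toward the C6–C7 bridge and cis to the aryl group | C=CC[C@]12C=C(OC)[C@@H](O)[C@](OC)(C1O[Si](CC)(CC)CC)[C@@H](c1cc(OC)c(O)c(OC)c1)[C@@H]2C | intermediate
30 | diacetate of 29 (C4–OAc and aryl–OAc) | C=CC[C@]12C=C(OC)[C@@H](OC(C)=O)[C@](OC)(C1O[Si](CC)(CC)CC)[C@@H](c1cc(OC)c(OC(C)=O)c(OC)c1)[C@@H]2C | intermediate
31 | 8-hydroxy diacetate (30 without the TES group) | C=CC[C@]12C=C(OC)[C@@H](OC(C)=O)[C@](OC)(C1O)[C@@H](c1cc(OC)c(OC(C)=O)c(OC)c1)[C@@H]2C | intermediate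
32 | 1-allyl-6-endo-(4-acetoxy-3,5-dimethoxyphenyl)-3,5-dimethoxy-7-exo-methyl-8-oxobicyclo[3.2.1]oct-2-en-4-yl acetate | C=CC[C@]12C=C(OC)[C@@H](OC(C)=O)[C@](OC)(C1=O)[C@@H](c1cc(OC)c(OC(C)=O)c(OC)c1)[C@@H]2C | intermediate
33 | (1S,4R,5S,6R,7S)-1-allyl-6-(4-hydroxy-3,5-dimethoxyphenyl)-3,5-dimethoxy-7-methyl-8-oxobicyclo[3.2.1]oct-2-en-4-yl acetate (CNP0373655.1) | C=CC[C@]12C=C(OC)[C@@H](OC(C)=O)[C@](OC)(C1=O)[C@@H](c1cc(OC)c(O)c(OC)c1)[C@@H]2C | target

**Step count and risks**

Total step count: 21. Longest linear sequence: 20 steps (steps 1, 2 and 4–21 from syringaldehyde; step 3 is a one-step side branch).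

Steps most likely to fail:

Step 9 (key step). The inside methyl group raises the barrier of the boat transition state, so at the temperature required the substrate may instead undergo one-centre epimerisation to the unreactive trans-divinylcyclopropane or lose the enol silyl group. Fallback, setting out from 18 and returning at 19: Bu4NF buffered with AcOH (THF, 0 °C) removes both silyl groups to give the free cis-divinylcyclopropanol phenol F1. KN(SiMe3)2 (2.2 equiv) with 18-crown-6 in THF at −78 → 0 °C forms the dipotassium cyclopropanolate; its alkoxide-accelerated Cope rearrangement, known for cis-1,2-divinylcyclopropanolates, which rearrange below 0 °C, should pass through the same boat geometry to the dipotassium enolate phenoxide F2. TBSCl at −78 °C then silylates both oxygens to give 19.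

Step 4. The chiral titanate may discriminate poorly between the enantiotopic faces on this conjugated α-alkoxy ester, and the low-valent titanium may also engage the enoate C=C and lower conversion. Fallback, setting out from 6 and 8 and returning at 10: the cyclopropanation is run with Ti(OiPr)4 alone (the catalytic achiral Kulinkovich protocol, cis selectivity unchanged), which gives 10 together with its mirror image, the enantiomeric cyclopropanol F3. The two are separated by preparative chromatography on a polysaccharide chiral stationary phase, and F3 is discarded.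

Step 10. Allyl bromide may attack the extended enolate at C3 instead of C1, or on the face syn to the C7 methyl group. Fallback, setting out from 19 and returning at 21: Me3SnOH (1,2-dichloroethane, 80 °C) hydrolyses the methyl ester to the cycloheptadienecarboxylic acid F4, and allyl bromide 20 with K2CO3 in DMF gives the allyl ester F5. LiN(iPr)2 in THF/HMPA at −78 °C followed by Me3SiCl gives the silyl ketene acetal F6. On warming to 20 °C this undergoes the Ireland–Claisen [3,3] shift, which can deliver allyl only to C1 and does so through a compact cyclic transition state on the face away from the C7 methyl, to give the trimethylsilyl ester F7. Aqueous work-up frees the C1-allyl acid F8, and Me3SiCHN2 in MeOH/toluene gives 21.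

**Further compounds**

F1 | step 9 | methyl (E)-2-[(1S,2R)-2-hydroxy-2-[(Z)-2-(4-hydroxy-3,5-dimethoxyphenyl)-1-methoxyethenyl]cyclopropyl]but-2-enoate | COC(=O)/C(=C/C)[C@@H]1C[C@]1(O)/C(OC)=C/c1cc(OC)c(O)c(OC)c1
F2 | step 9 | dipotassium enolate phenoxide of methyl (6R,7S)-6-(4-hydroxy-3,5-dimethoxyphenyl)-5-methoxy-7-methyl-4-oxocyclohept-1-ene-1-carboxylate | COC(=O)C1=CCC([O-])=C(OC)[C@@H](c2cc(OC)c([O-])c(OC)c2)[C@@H]1C.[K+].[K+]
F3 | step 4 | (1S,2S)-1-[(Z)-2-Ar-1-methoxyethenyl]-2-[2-(triethylsilyloxy)ethyl]cyclopropan-1-ol (enantiomer of 10) | CC[Si](CC)(CC)OCC[C@H]1C[C@@]1(O)/C(OC)=C/c1cc(OC)c(O[Si](C)(C)C(C)(C)C)c(OC)c1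
F4 | step 10 | (6R,7S)-6-Ar-4-(tert-butyldimethylsilyloxy)-5-methoxy-7-methylcyclohepta-1,4-diene-1-carboxylic acid | OC(=O)C1=CCC(O[Si](C)(C)C(C)(C)C)=C(OC)[C@@H](c2cc(OC)c(O[Si](C)(C)C(C)(C)C)c(OC)c2)[C@@H]1C
F5 | step 10 | allyl (6R,7S)-6-Ar-4-(tert-butyldimethylsilyloxy)-5-methoxy-7-methylcyclohepta-1,4-diene-1-carboxylate | C=CCOC(=O)C1=CCC(O[Si](C)(C)C(C)(C)C)=C(OC)[C@@H](c2cc(OC)c(O[Si](C)(C)C(C)(C)C)c(OC)c2)[C@@H]1C
F6 | step 10 | allyl trimethylsilyl ketene acetal of F5 (exocyclic C8=C1, ring alkenes C2=C3 and C4=C5) | C=CCOC(O[Si](C)(C)C)=C1C=CC(O[Si](C)(C)C(C)(C)C)=C(OC)[C@@H](c2cc(OC)c(O[Si](C)(C)C(C)(C)C)c(OC)c2)[C@@H]1C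
F7 | step 10 | trimethylsilyl (1R,6R,7S)-1-allyl-6-Ar-4-(tert-butyldimethylsilyloxy)-5-methoxy-7-methylcyclohepta-2,4-diene-1-carboxylate | C=CC[C@@]1(C(=O)O[Si](C)(C)C)C=CC(O[Si](C)(C)C(C)(C)C)=C(OC)[C@@H](c2cc(OC)c(O[Si](C)(C)C(C)(C)C)c(OC)c2)[C@@H]1C
F8 | step 10 | (1R,6R,7S)-1-allyl-6-Ar-4-(tert-butyldimethylsilyloxy)-5-methoxy-7-methylcyclohepta-2,4-diene-1-carboxylic acid | C=CC[C@@]1(C(=O)O)C=CC(O[Si](C)(C)C(C)(C)C)=C(OC)[C@@H](c2cc(OC)c(O[Si](C)(C)C(C)(C)C)c(OC)c2)[C@@H]1C
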